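A small charge of nucleophile, 1.1 equiv on 0.68 M of electrophile in the winter run, left 64.1% of the electrophile after 30.0 min. The bench rule is to count half-lives: if the nucleophile can be treated as constant (pseudo-first-order), the half-lives passed in a fixed time grow in proportion to the nucleophile charged.

| setting | winter | dusk | Tuesday's | Monday's |
|---|---|---|---|---|
| electrophile | 0.68 M | 0.68 M | 0.68 M | 0.68 M |
| nucleophile | 1.1 equiv | 3.3 equiv | 1.50 equiv | 3.80 equiv |
| remark | run made earlier | run made earlier |  |  |
| time |  |  | 30 min | 30 min |

| run | time / min | target / % | over-reaction product / % | electrophile / % | isomer of the product / % |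
|---|---|---|---|---|---|
| winter | 2.50 | 4.1 | 0.5 | 94.3 | 0.9 |
| winter | 4.00 | 7.9 | 0 | 91.3 | 2.0 |
| winter | 6.00 | 10.4 | 0.8 | 87.8 | 3.1 |
| winter | 8.00 | 12.0 | 0.4 | 84.8 | 3.8 |
| winter | 12.0 | 16.2 | 0.5 | 77.3 | 6.6 |
| winter | 20.0 | 19.9 | 1.6 | 70.5 | 11.1 |
| winter | 30.0 | 21.3 | 1.3 | 64.1 | 13.1 |
| dusk | 4.00 | 18.1 | 2.9 | 76.6 | 2.3 |
| dusk | 8.00 | 28.1 | 4.1 | 61.9 | 10.5 |
| dusk | 12.0 | 29.9 | 3.2 | 47.6 | 15.9 |
| dusk | 15.0 | 31.8 | 8.2 | 41.6 | 18.5 |
| dusk | 20.0 | 34.4 | 12.7 | 34.5 | 24.5 |
| dusk | 25.0 | 33.9 | 13.7 | 26.7 | 23.6 |
| dusk | 30.0 | 34.9 | 18.1 | 21.5 | 27.2 |

(each reading ± 1 percentage point)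



- which of these there is most of at the end, counted by the electrophile in it, Tuesday's (over-reaction product / electrophile / target / isomer of the product)
- which of these there is most of at the end, counted by the electrophile in it, Monday's (over-reaction product / electrophile / target / isomer of the product)
- how much there is at the end of the one of these that leads, in percent of the electrophile charged: Tuesday's
- how much there is at the end of the one of these that leads, in percent of the electrophile charged: Monday's

The count n is ln(charged/left)/ln(2). The winter run passed 0.642 half-lives on 0.748 M of nucleophile, which gives 0.858 M⁻¹ for H, the half-lives passed in 30 min per molar of nucleophile charged. The dusk run passed 2.22, which is 3.46 times the winter count for 3.00 times the charge. Its H, read the same way, is 0.988 M⁻¹. The counts stand further apart than the charges, and that is the border of the rule: the two readings of H differ, so for each new flask we borrow H from the run nearer in charge.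

For Tuesday's the winter H leaves 54.5% of the electrophile, more than the other three together, so electrophile leads. For Monday's the dusk H leaves 17.0%. Target in the dusk run read 34.4%, 33.9% and 34.9% over its last readings, above the isomer of the product at 27.2%, so we expect target to lead Monday's near that reading.

The forecast gives electrophile at 53% (49% to 57%) for Tuesday's, a little below our figure, and target at 35% (32.5% to 37.5%) for Monday's, saying “Target has plateaued near 35, since faster formation is offset by more over-reaction”.

Tuesday's ends with electrophile leading at 53.6%, and Monday's with target leading at 35.3%.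

    nucleophile + target → over-reaction product (k = 2.30 × 10⁻⁴ M⁻¹ s⁻¹)
    target ⇌ isomer of the product (K = 0.800, k = 0.00170 s⁻¹)
    nucleophile + acid set free ⇌ protonated nucleophile, settled at all times (K = 8100 M⁻¹)
    electrophile + nucleophile → acid set free + target (k = 5.70 × 10⁻⁴ M⁻¹ s⁻¹)

Tuesday's electrophile passed 0.898 half-lives, so H there is 0.881 M⁻¹, while its half-life by the making of target, with the other concentrations as charged, is 20 min, which fits 1.50 half-lives into 30 min, more than were counted, and at the end of Tuesday's 36% of the nucleophile charged stood free, beside 0.315 M of protonated nucleophile. The neighbour at 0.17 M with Tuesday's equivalents, for which the winter H reckons 85.9% left, ended with 80% of its electrophile.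

(The numbers in the tables stem from a simulated flask from invented constants; scatter was added.)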